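**Strategy.** Everything rests on cutting the cyclohexanone ring (ring B) away from the catechol ring (ring A) at C1–C8a and C4–C4a. Ring A carries four contiguous substituents (C4a, C8a, O8, O7), so it enters as a 3,4-dioxygenated aryne with its triple bond between C4a and C8a. The oxygen on C8 steers a sulfone-stabilised C4 carbanion to C4a. The C8a anion then acylates on the tethered C1 ester, closing ring B in one operation. The precursor is an open-chain γ-naphthyl-γ-sulfonyl butanoate. The sulfone is later expelled by the para-hydroxynaphthyl group, and the resulting quinone methide is reduced enantioselectively to set C4 as (S).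

Key step: step 9

Numbering: C1–C8a is the tetralone (C1 carbonyl, C4 stereocentre, O7 and O8 the catechol oxygens). Primed numbers are the naphthalene (C1' bonded to C4, O4' the free hydroxyl, O8' the methoxy oxygen).

Catalyst: TRIP, that is 3,3'-bis(2,4,6-triisopropylphenyl)-1,1'-binaphthyl-2,2'-diyl hydrogen phosphate, is used as the enantiomer leaving open the face of C4 that leads to (S); the sense would be checked on the first run.

Step 1
Reactants: 1 1,5-dimethoxynaphthalene
Product: 3 4,8-dimethoxynaphthalene-1-carbaldehyde, via aryl iminium chloride 2 (not isolated)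
Conditions: POCl3, DMF, toluene, 0 to 90 °C; then aq NaOAc
Reagents that add atoms: DMF, CN(C)C=O; water, O
Why: Vilsmeier–Haack formylation: the chloroiminium ion attacks para to a methoxy group, the two such positions of the C2-symmetric 1 are equivalent so only one regioisomer can form, the iminium group deactivates the system against a second attack, and 2 is hydrolysed on work-up.

Step 2
Reactants: 3 4,8-dimethoxynaphthalene-1-carbaldehyde
Product: 5 4-(allyloxy)-8-methoxynaphthalene-1-carbaldehyde, via sodium naphtholate 4 (not isolated)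
Conditions: NaSEt (1.1 equiv), DMF, 100 °C; then allyl bromide, rt to 50 °C
Reagents that add atoms: allyl bromide, C=CCBr
Why: SN2 O-demethylation followed by Williamson etherification: thiolate takes the methyl group whose aryloxide is the better leaving group, that is O4, which is conjugated with the para formyl group like a vinylogous carboxylate, while O8 lies on the other ring outside this conjugation, and naphtholate 4 is allylated in the same flask.

Step 3
Reactants: 5 4-(allyloxy)-8-methoxynaphthalene-1-carbaldehyde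
Product: 7 1-(allyloxy)-5-methoxy-4-[(phenylsulfonyl)methyl]naphthalene, via naphthylmethanol 6 (not isolated)
Conditions: NaBH4, THF–MeOH, 0 °C; then PhSO2Na (2 equiv), HCO2H, rt
Reagents that add atoms: sodium benzenesulfinate, [Na+].[O-]S(=O)c1ccccc1
Why: Borohydride reduction followed by SN1-type dehydrative sulfonylation: formic acid ionises the electron-rich naphthylmethanol 6, the soft sulfur of the sulfinate captures the cation, and any O-bound sulfinate ester re-ionises until the stable sulfone is reached.

Step 4
Reactants: 7 1-(allyloxy)-5-methoxy-4-[(phenylsulfonyl)methyl]naphthalene; 8 methyl acrylate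
Product: 9 methyl 4-[4-(allyloxy)-8-methoxynaphthalen-1-yl]-4-(phenylsulfonyl)butanoate (racemic)
Conditions: KOtBu (0.2 equiv), THF, −20 to 0 °C
Reagents that add atoms: none
Why: Base-catalysed Michael addition: the sulfonyl carbanion adds to the acrylate, the ester enolate passes the proton on and carries the chain, a second addition is held back by crowding between the peri methoxy group and the now tertiary carbon, and the new centre is racemic, which is of no consequence because it is deprotonated in step 9.

Step 5
Reactants: 10 pyrogallol (benzene-1,2,3-triol)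
Product: 11 2,2-diphenyl-1,3-benzodioxol-4-ol
Conditions: Ph2CCl2 (1.1 equiv), Ph2O, 175 °C
Reagents that add atoms: dichlorodiphenylmethane, ClC(Cl)(c1ccccc1)c1ccccc1
Why: Ketalisation of a catechol by a gem-dichloride: one carbon can bridge only two neighbouring oxygens in a five-membered ring, so exactly one hydroxyl group stays free, and it is the one next to the protected pair, as the aryne requires.

Step 6
Reactants: 11 2,2-diphenyl-1,3-benzodioxol-4-ol
Product: 12 2,2-diphenyl-1,3-benzodioxol-4-yl N-isopropylcarbamate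
Conditions: i-PrNCO, Et3N (cat.), CH2Cl2, rt
Reagents that add atoms: isopropyl isocyanate, CC(C)N=C=O
Why: Addition of the phenol to the isocyanate gives the N-monoalkyl carbamate, a strong directing group for metalation that can later be removed by mild base.

Step 7
Reactants: 12 2,2-diphenyl-1,3-benzodioxol-4-yl N-isopropylcarbamate
Product: 16 2,2-diphenyl-5-(trimethylsilyl)-1,3-benzodioxol-4-yl N-isopropylcarbamate, via N-silyl carbamate 13 (not isolated), via aryllithium 14 (not isolated), via N,C-disilyl carbamate 15 (not isolated)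
Conditions: t-BuMe2SiOTf, TMEDA, Et2O, 0 °C to rt; n-BuLi, TMEDA, −78 °C; Me3SiCl, −78 °C to rt; aq NaHSO4
Reagents that add atoms: chlorotrimethylsilane, C[Si](C)(C)Cl
Why: Directed ortho-metalation: transient N-silylation (13) blocks the N–H so that no aryloxide is lost, n-BuLi/TMEDA lithiates the only position ortho to the carbamate (14), Me3SiCl traps it (15), and the N–Si bond is cleaved in the acidic work-up.

Step 8
Reactants: 16 2,2-diphenyl-5-(trimethylsilyl)-1,3-benzodioxol-4-yl N-isopropylcarbamate
Product: 18 2,2-diphenyl-5-(trimethylsilyl)-1,3-benzodioxol-4-yl trifluoromethanesulfonate, via silylphenol 17 (not isolated)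
Conditions: DBU, Et2NH, MeCN, 40 °C; then PhNTf2, rt
Reagents that add atoms: N-phenylbis(trifluoromethanesulfonimide), O=S(=O)(N(c1ccccc1)S(=O)(=O)C(F)(F)F)C(F)(F)F
Why: E1cB cleavage of the carbamate (DBU removes the N–H proton, isopropyl isocyanate leaves and is trapped by Et2NH) followed by O-sulfonylation of the phenoxide of 17 in the same flask gives the 2-silylaryl triflate.

Step 9
Reactants: 9 methyl 4-[4-(allyloxy)-8-methoxynaphthalen-1-yl]-4-(phenylsulfonyl)butanoate; 18 2,2-diphenyl-5-(trimethylsilyl)-1,3-benzodioxol-4-yl trifluoromethanesulfonate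
Product: 22 rac-4-[4-(allyloxy)-8-methoxynaphthalen-1-yl]-7,8-(diphenylmethylenedioxy)-4-(phenylsulfonyl)-3,4-dihydronaphthalen-1(2H)-one, via potassium carbanion 19 (not isolated), via aryne 20 (not isolated), via aryl anion 21 (not isolated)
Conditions: KN(SiMe3)2 (0.2 equiv), THF, −78 to 0 °C; then silyl triflate 18 (1.3 equiv), KF (3 equiv), 18-crown-6 (3 equiv), 4 Å MS, THF, 0 °C to rt
Reagents that add atoms: none
Why: Fluoride removes the silyl group of 18 and triflate leaves, giving aryne 20 with its triple bond between the future C4a and C8a, while carbanion 19 is formed from 9 by the initiator and afterwards by the methoxide that each ring closure releases. Carbanion 19 (future C4) adds to the aryne carbon remote from the dioxole oxygen (future C4a), because the C8–O bond distorts the aryne so that this carbon is the more linear and electrophilic one, the developing charge in 21 sits at C8a beside the withdrawing oxygen, and the remote carbon is also the less hindered. Aryl anion 21 then attacks the ester carbonyl in a 6-exo-trig acyl substitution and expels methoxide, which forms C1–C8a and closes ring B. The closest known reaction type is the anionic aryne annulation (carbanion addition followed by intramolecular acylation), as in the Hauser-type annulation of sulfonyl- or cyanophthalide anions with arynes. The quaternary centre C4 arises racemic and needs no control, since step 11 erases it and sets it anew. The step needs regioselectivity, secured by O8 as described, and ring closure ahead of protonation of 21, secured by the aprotic medium, the sieves that take up methanol and the gem-disubstitution at C4 that folds the chain towards C8a.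

Step 10
Reactants: 22 rac-4-[4-(allyloxy)-8-methoxynaphthalen-1-yl]-7,8-(diphenylmethylenedioxy)-4-(phenylsulfonyl)-3,4-dihydronaphthalen-1(2H)-one
Product: 23 rac-4-(4-hydroxy-8-methoxynaphthalen-1-yl)-7,8-(diphenylmethylenedioxy)-4-(phenylsulfonyl)-3,4-dihydronaphthalen-1(2H)-one
Conditions: Pd(PPh3)4 (5 mol %), PhSO2H (1.5 equiv), CH2Cl2, 0 °C to rt; used without chromatography
Reagents that add atoms: none
Why: Tsuji–Trost-type deallylation: zerovalent palladium ionises the allyl aryl ether and the sulfinic acid takes up the allyl fragment without any base that could trigger loss of the tertiary sulfone, while the surplus sulfinate returns any C4 centre that ionises early to 23.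

Step 11
Reactants: 23 rac-4-(4-hydroxy-8-methoxynaphthalen-1-yl)-7,8-(diphenylmethylenedioxy)-4-(phenylsulfonyl)-3,4-dihydronaphthalen-1(2H)-one
Product: 25 (S)-4-(4-hydroxy-8-methoxynaphthalen-1-yl)-7,8-(diphenylmethylenedioxy)-3,4-dihydronaphthalen-1(2H)-one, via quinone methide 24 (not isolated)
Conditions: TRIP (10 mol %, enantiomer giving (S)-25), Hantzsch ester (diethyl 2,6-dimethyl-1,4-dihydropyridine-3,5-dicarboxylate, 1.5 equiv), CH2Cl2, −20 °C to rt, slow addition of 23
Reagents that add atoms: none
Why: Chiral-phosphoric-acid-catalysed asymmetric 1,6-transfer hydrogenation of a para-quinone methide made in situ: the free O4'–H pushes sulfinate out of both enantiomers of 23 to the same planar 24 (so the step is enantioconvergent), the acid binds the quinone methide oxygen and the N–H of the Hantzsch ester at once, and its 3,3'-aryl walls leave one face of C4 open to hydride, which sets (S).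

Step 12
Reactants: 25 (S)-4-(4-hydroxy-8-methoxynaphthalen-1-yl)-7,8-(diphenylmethylenedioxy)-3,4-dihydronaphthalen-1(2H)-one
Product: 26 (S)-7,8-dihydroxy-4-(4-hydroxy-8-methoxynaphthalen-1-yl)-3,4-dihydronaphthalen-1(2H)-one
Conditions: H2 (1 atm), Pd(OH)2/C, THF–MeOH, rt
Reagents that add atoms: none
Why: Hydrogenolysis of the two benzhydrylic C–O bonds of the ketal under neutral conditions frees the catechol, while the aryl methyl ether, the conjugated ketone and the C4–H centre, which has no pathway to epimerise here, are left as they are.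

**Compound list**

1 | 1,5-dimethoxynaphthalene | COc1cccc2c(OC)cccc12 | starting material
2 | (4,8-dimethoxynaphthalen-1-yl)methylidene-dimethyliminium chloride | C[N+](C)=Cc1ccc(OC)c2cccc(OC)c12.[Cl-] | intermediate
3 | 4,8-dimethoxynaphthalene-1-carbaldehyde | COc1ccc(C=O)c2c(OC)cccc12 | intermediate
4 | sodium 4-formyl-5-methoxynaphthalen-1-olate | [Na+].[O-]c1ccc(C=O)c2c(OC)cccc12 | intermediate
5 | 4-(allyloxy)-8-methoxynaphthalene-1-carbaldehyde | C=CCOc1ccc(C=O)c2c(OC)cccc12 | intermediate
6 | [4-(allyloxy)-8-methoxynaphthalen-1-yl]methanol | C=CCOc1ccc(CO)c2c(OC)cccc12 | intermediate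
7 | 1-(allyloxy)-5-methoxy-4-[(phenylsulfonyl)methyl]naphthalene | C=CCOc1ccc(CS(=O)(=O)c3ccccc3)c2c(OC)cccc12 | intermediate
8 | methyl acrylate | C=CC(=O)OC | starting material
9 | methyl 4-[4-(allyloxy)-8-methoxynaphthalen-1-yl]-4-(phenylsulfonyl)butanoate (racemic) | COC(=O)CCC(c1ccc(OCC=C)c2cccc(OC)c12)S(=O)(=O)c1ccccc1 | intermediate
10 | pyrogallol | Oc1cccc(O)c1O | starting material
11 | 2,2-diphenyl-1,3-benzodioxol-4-ol | Oc1cccc2OC(c3ccccc3)(c3ccccc3)Oc12 | intermediate
12 | 2,2-diphenyl-1,3-benzodioxol-4-yl N-isopropylcarbamate | CC(C)NC(=O)Oc1cccc2OC(c3ccccc3)(c3ccccc3)Oc12 | intermediate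
13 | N-(tert-butyldimethylsilyl) derivative of 12 | CC(C)N(C(=O)Oc1cccc2OC(c3ccccc3)(c3ccccc3)Oc12)[Si](C)(C)C(C)(C)C | intermediate
14 | 5-lithio derivative of 13 | [Li]c1ccc2OC(c3ccccc3)(c3ccccc3)Oc2c1OC(=O)N(C(C)C)[Si](C)(C)C(C)(C)C | intermediate
15 | 5-(trimethylsilyl) derivative of 13 | CC(C)N(C(=O)Oc1c([Si](C)(C)C)ccc2OC(c3ccccc3)(c3ccccc3)Oc12)[Si](C)(C)C(C)(C)C | intermediate
16 | 2,2-diphenyl-5-(trimethylsilyl)-1,3-benzodioxol-4-yl N-isopropylcarbamate | CC(C)NC(=O)Oc1c([Si](C)(C)C)ccc2OC(c3ccccc3)(c3ccccc3)Oc12 | intermediate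
17 | 2,2-diphenyl-5-(trimethylsilyl)-1,3-benzodioxol-4-ol | Oc1c([Si](C)(C)C)ccc2OC(c3ccccc3)(c3ccccc3)Oc12 | intermediate
18 | 2,2-diphenyl-5-(trimethylsilyl)-1,3-benzodioxol-4-yl trifluoromethanesulfonate | C[Si](C)(C)c1ccc2OC(c3ccccc3)(c3ccccc3)Oc2c1OS(=O)(=O)C(F)(F)F | intermediate
19 | potassium salt of the α-sulfonyl carbanion of 9 | [K+].COC(=O)CC[C-](c1ccc(OCC=C)c2cccc(OC)c12)S(=O)(=O)c1ccccc1 | intermediate
20 | 4,5-didehydro-2,2-diphenyl-1,3-benzodioxole (aryne) | C1#CC=CC2=C1OC(c1ccccc1)(c1ccccc1)O2 | intermediate
21 | potassium aryl anion from addition of 19 to 20 (charge on the carbon next to the dioxole oxygen) | [K+].COC(=O)CCC(c1ccc(OCC=C)c2cccc(OC)c12)(S(=O)(=O)c1ccccc1)c1ccc2OC(c3ccccc3)(c3ccccc3)Oc2[c-]1 | intermediate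
22 | rac-4-[4-(allyloxy)-8-methoxynaphthalen-1-yl]-7,8-(diphenylmethylenedioxy)-4-(phenylsulfonyl)-3,4-dihydronaphthalen-1(2H)-one | O=C1CCC(c2ccc(OCC=C)c3cccc(OC)c23)(S(=O)(=O)c2ccccc2)c2ccc3OC(c4ccccc4)(c4ccccc4)Oc3c12 | intermediate
23 | rac-4-(4-hydroxy-8-methoxynaphthalen-1-yl)-7,8-(diphenylmethylenedioxy)-4-(phenylsulfonyl)-3,4-dihydronaphthalen-1(2H)-one | O=C1CCC(c2ccc(O)c3cccc(OC)c23)(S(=O)(=O)c2ccccc2)c2ccc3OC(c4ccccc4)(c4ccccc4)Oc3c12 | intermediate
24 | para-quinone methide with the C4=C1' double bond (double-bond geometry open) | COc1cccc2C(=O)C=CC(=C3CCC(=O)c4c3ccc3OC(c5ccccc5)(c5ccccc5)Oc43)c12 | intermediate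
25 | (S)-4-(4-hydroxy-8-methoxynaphthalen-1-yl)-7,8-(diphenylmethylenedioxy)-3,4-dihydronaphthalen-1(2H)-one | COc1cccc2c(O)ccc([C@@H]3CCC(=O)c4c3ccc3OC(c5ccccc5)(c5ccccc5)Oc43)c12 | intermediate
26 | (S)-7,8-dihydroxy-4-(4-hydroxy-8-methoxynaphthalen-1-yl)-3,4-dihydronaphthalen-1(2H)-one | COc1cccc2c(O)ccc([C@@H]3CCC(=O)c4c3ccc(O)c4O)c12 | target

**Total step count:** 12. **Longest linear sequence:** 8 (steps 1–4 and 9–12; the aryne branch, steps 5–8 and 9–12, is equally long).

**Steps most likely to fail**

1. **Step 9.**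
   - What may go wrong: the crowded tertiary carbanion may add too slowly. The aryl anion may be protonated, by the C2–H of its own chain or by methanol, before it closes the ring. The strained product may lose sulfinate under the basic conditions, with aromatisation of ring B.
   - Fallback (sets out from 9, uses 18, returns at 25): the carbanion/ester pair is replaced by a 2-oxyfuran diene, so both bonds are made by a [4+2] cycloaddition and the lactone oxygen serves as a temporary bridge. Oxidative desulfonylation of 9 (KN(SiMe3)2, then Me3SiOOSiMe3) would give methyl 4-[4-(allyloxy)-8-methoxynaphthalen-1-yl]-4-oxobutanoate F1. Saponification (LiOH) would give 4-[4-(allyloxy)-8-methoxynaphthalen-1-yl]-4-oxobutanoic acid F2, and Ac2O/NaOAc the enol lactone 5-[4-(allyloxy)-8-methoxynaphthalen-1-yl]furan-2(3H)-one F3. With CsF in MeCN, F3 is deprotonated to its aromatic 2-furanolate. This takes up aryne 20 (from 18) across C5 and C2, the electron-rich aryl-bearing C5 bonding to the aryne carbon remote from O8. The oxa-bridged alkoxide then opens to 4-[4-(allyloxy)-8-methoxynaphthalen-1-yl]-4-hydroxy-7,8-(diphenylmethylenedioxy)naphthalen-1(4H)-one F4. Conjugate reduction with [(Ph3P)CuH]6 would give 4-[4-(allyloxy)-8-methoxynaphthalen-1-yl]-4-hydroxy-7,8-(diphenylmethylenedioxy)-3,4-dihydronaphthalen-1(2H)-one F5. Deallylation (Pd(PPh3)4, morpholine) would give 4-hydroxy-4-(4-hydroxy-8-methoxynaphthalen-1-yl)-7,8-(diphenylmethylenedioxy)-3,4-dihydronaphthalen-1(2H)-one F6. Under the conditions of step 11, F6 loses water to the same quinone methide 24 and gives 25.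

2. **Step 11.**
   - What may go wrong: deprotonation of the quinone methide at C3 followed by enolisation of the ketone would aromatise ring B irreversibly. Facial selectivity may be poor because the quinone methide can adopt two double-bond geometries, and because the liberated sulfinic acid may catalyse an unselective background reduction.
   - Fallback (sets out from 22, returns at 25): no cation or quinone methide is formed at C4, and a temporary stereocentre at C1 carries the chirality instead. Asymmetric transfer hydrogenation of 22 (RuCl[(S,S)-TsDPEN](p-cymene), HCO2H–Et3N, CH2Cl2) fixes C1 as (S) in both C4 epimers. This gives (1S)-4-[4-(allyloxy)-8-methoxynaphthalen-1-yl]-7,8-(diphenylmethylenedioxy)-4-(phenylsulfonyl)-1,2,3,4-tetrahydronaphthalen-1-ol F7. Electron-transfer desulfonylation (Mg, MeOH) passes through a C4 carbanion common to both epimers, and its protonation gives two diastereomers that differ only at C4 and are separated by chromatography. The isomer kept is (1S,4S)-4-[4-(allyloxy)-8-methoxynaphthalen-1-yl]-7,8-(diphenylmethylenedioxy)-1,2,3,4-tetrahydronaphthalen-1-ol F8. Oxidation with Dess–Martin periodinane removes the temporary centre and gives (S)-4-[4-(allyloxy)-8-methoxynaphthalen-1-yl]-7,8-(diphenylmethylenedioxy)-3,4-dihydronaphthalen-1(2H)-one F9. Deallylation as in step 10 gives 25.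

3. **Step 2.**
   - What may go wrong: thiolate may attack the wrong methyl ether or both.
   - Fallback (sets out from 3, returns at 5): the two oxygens are told apart by hydrogen bonding instead of leaving-group ability. Exhaustive demethylation (BBr3, CH2Cl2) would give 4,8-dihydroxynaphthalene-1-carbaldehyde F10. One equivalent of allyl bromide with KHCO3 in DMF alkylates only the more acidic O4–H, because O8–H is locked in a hydrogen bond to the peri formyl group. This gives 4-(allyloxy)-8-hydroxynaphthalene-1-carbaldehyde F11. Methylation (MeI, K2CO3, DMF) then gives 5.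

**Further compounds**

F1 | step 9 | methyl 4-[4-(allyloxy)-8-methoxynaphthalen-1-yl]-4-oxobutanoate | COC(=O)CCC(=O)c1ccc(OCC=C)c2cccc(OC)c12
F2 | step 9 | 4-[4-(allyloxy)-8-methoxynaphthalen-1-yl]-4-oxobutanoic acid | OC(=O)CCC(=O)c1ccc(OCC=C)c2cccc(OC)c12
F3 | step 9 | 5-[4-(allyloxy)-8-methoxynaphthalen-1-yl]furan-2(3H)-one | O=C1CC=C(O1)c1ccc(OCC=C)c2cccc(OC)c12
F4 | step 9 | 4-[4-(allyloxy)-8-methoxynaphthalen-1-yl]-4-hydroxy-7,8-(diphenylmethylenedioxy)naphthalen-1(4H)-one (racemic) | O=C1C=CC(O)(c2ccc(OCC=C)c3cccc(OC)c23)c2ccc3OC(c4ccccc4)(c4ccccc4)Oc3c12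
F5 | step 9 | 4-[4-(allyloxy)-8-methoxynaphthalen-1-yl]-4-hydroxy-7,8-(diphenylmethylenedioxy)-3,4-dihydronaphthalen-1(2H)-one (racemic) | O=C1CCC(O)(c2ccc(OCC=C)c3cccc(OC)c23)c2ccc3OC(c4ccccc4)(c4ccccc4)Oc3c12
F6 | step 9 | 4-hydroxy-4-(4-hydroxy-8-methoxynaphthalen-1-yl)-7,8-(diphenylmethylenedioxy)-3,4-dihydronaphthalen-1(2H)-one (racemic) | O=C1CCC(O)(c2ccc(O)c3cccc(OC)c23)c2ccc3OC(c4ccccc4)(c4ccccc4)Oc3c12
F7 | step 11 | (1S)-4-[4-(allyloxy)-8-methoxynaphthalen-1-yl]-7,8-(diphenylmethylenedioxy)-4-(phenylsulfonyl)-1,2,3,4-tetrahydronaphthalen-1-ol (both C4 epimers) | O[C@H]1CCC(c2ccc(OCC=C)c3cccc(OC)c23)(S(=O)(=O)c2ccccc2)c2ccc3OC(c4ccccc4)(c4ccccc4)Oc3c12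
F8 | step 11 | (1S,4S)-4-[4-(allyloxy)-8-methoxynaphthalen-1-yl]-7,8-(diphenylmethylenedioxy)-1,2,3,4-tetrahydronaphthalen-1-ol | O[C@H]1CC[C@@H](c2ccc(OCC=C)c3cccc(OC)c23)c2ccc3OC(c4ccccc4)(c4ccccc4)Oc3c12
F9 | step 11 | (S)-4-[4-(allyloxy)-8-methoxynaphthalen-1-yl]-7,8-(diphenylmethylenedioxy)-3,4-dihydronaphthalen-1(2H)-one | O=C1CC[C@@H](c2ccc(OCC=C)c3cccc(OC)c23)c2ccc3OC(c4ccccc4)(c4ccccc4)Oc3c12
F10 | step 2 | 4,8-dihydroxynaphthalene-1-carbaldehyde | O=Cc1ccc(O)c2cccc(O)c12
F11 | step 2 | 4-(allyloxy)-8-hydroxynaphthalene-1-carbaldehyde | O=Cc1ccc(OCC=C)c2cccc(O)c12
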